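The route rests on one disconnection (chain numbered C1, enoate carboxyl, to C14): the oxirane C5–O bond is traced back to a ring C5–C10 carbon–carbon bond, so that C4, the quaternary C5 and the 1,3-related C7 methyl sit on a 2,2,4-trisubstituted cyclohexanone (ring C5–C10, carbonyl C10) where the chair fixes them. The key step, a Baeyer–Villiger oxidation, inserts oxygen between C10 and C5 with retention and expands the carbocycle to an oxepan-2-one; opening this lactone later frees C10 for chain extension and the C5 oxygen for closure of the oxirane (O, C4, C5). Its precursor is the C4 mesylate of the aldol adduct of (4R)-2,4-dimethylcyclohexanone with ethyl (E)-3-methyl-4-oxobut-2-enoate.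

Key step: step 6

Remark: the (S,S) lithium amide of step 1 is assumed to give the (R) enol ether, the sense known for this base class with 4-alkylcyclohexanones (the antipodal amine is used should the sense prove opposite), and the enzyme of step 12 is assumed to be picked from a commercial ketoreductase panel by screening for the anti (12R,13R) product.

Step 1
Reactants: 1 4-methylcyclohexanone
Product: 2 trimethyl{[(4R)-4-methylcyclohex-1-en-1-yl]oxy}silane
Conditions: (S,S)-bis(1-phenylethyl)amine, n-BuLi, Me3SiCl (internal quench), THF, −100 °C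
Reagents that add atoms: chlorotrimethylsilane, C[Si](C)(C)Cl
Why: Enantioselective deprotonation of the prochiral ketone by a C2-symmetric chiral lithium amide under internal silyl quench distinguishes the two enantiotopic axial α-hydrogens, so the enol ether double bond is placed on the C5 side and the C7 methine (ring C4) becomes the R stereocentre.

Step 2
Reactants: 2 trimethyl{[(4R)-4-methylcyclohex-1-en-1-yl]oxy}silane; 3 iodomethane
Product: 5 (4R)-2,4-dimethylcyclohexan-1-one (C2 epimers), via lithium enolate 4 (not isolated)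
Conditions: MeLi, THF, 0 °C → rt; MeI, −78 → 0 °C
Reagents that add atoms: iodomethane 3, CI
Why: Methyllithium cleaves the O–Si bond to the regiodefined lithium enolate, whose SN2 methylation puts the methyl on C5; the configuration created at C5 is irrelevant because C5 is enolised again in step 3, and C7 is untouched.

Step 3
Reactants: 5 (4R)-2,4-dimethylcyclohexan-1-one
Product: 6 trimethyl{[(4R)-2,4-dimethylcyclohex-1-en-1-yl]oxy}silane
Conditions: Me3SiCl, NaI, Et3N, MeCN, rt
Reagents that add atoms: chlorotrimethylsilane, C[Si](C)(C)Cl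
Why: Enol silylation under equilibrating conditions (iodotrimethylsilane formed in situ, amine base) favours the more substituted C5=C10 enol ether and so fixes the site of the next enolate; the minor C9 regioisomer should end as a separable secondary aldol by-product after step 4.

Step 4
Reactants: 6 trimethyl{[(4R)-2,4-dimethylcyclohex-1-en-1-yl]oxy}silane; 7 ethyl (2E)-3-methyl-4-oxobut-2-enoate
Product: 9 ethyl (2E,4R)-4-[(1R,5R)-1,5-dimethyl-2-oxocyclohexyl]-4-hydroxy-3-methylbut-2-enoate, via lithium enolate 8 (not isolated)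
Conditions: MeLi, THF, 0 °C → rt; 7, −78 °C; AcOH, −78 °C
Reagents that add atoms: ethyl (2E)-3-methyl-4-oxobut-2-enoate 7, CCOC(=O)/C=C(\C)C=O
Why: Lithium enolate aldol addition (1,2 to the aldehyde) through a Zimmerman–Traxler chair: the tetrasubstituted enolate reacts by axial attack on the ring face trans to the equatorial C7 methyl, which sets C5 (R, C5 and C7 methyls cis), and with ring carbon C6 in the E position and the aldehyde residue equatorial the C4 hydroxyl falls syn to the C5 methyl, which sets C4 (R); the cold acidic quench forestalls retro-aldol and conjugate addition.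

Step 5
Reactants: 9 ethyl (2E,4R)-4-[(1R,5R)-1,5-dimethyl-2-oxocyclohexyl]-4-hydroxy-3-methylbut-2-enoate
Product: 10 ethyl (2E,4R)-4-[(1R,5R)-1,5-dimethyl-2-oxocyclohexyl]-3-methyl-4-[(methylsulfonyl)oxy]but-2-enoate
Conditions: MsCl, Et3N, CH2Cl2, −10 °C
Reagents that add atoms: methanesulfonyl chloride, CS(=O)(=O)Cl
Why: Sulfonylation of the secondary alcohol through sulfene proceeds with retention at C4, cannot be followed by β-elimination because C5 carries no hydrogen, and the mesylate blocks retro-aldol, removes the hydroxyl that could direct a peracid to C2=C3 and later serves as the leaving group.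

Step 6
Reactants: 10 ethyl (2E,4R)-4-[(1R,5R)-1,5-dimethyl-2-oxocyclohexyl]-3-methyl-4-[(methylsulfonyl)oxy]but-2-enoate
Product: 11 ethyl (2E,4R)-4-[(2R,4R)-2,4-dimethyl-7-oxooxepan-2-yl]-3-methyl-4-[(methylsulfonyl)oxy]but-2-enoate
Conditions: mCPBA, NaHCO3 (solid buffer), CH2Cl2, 0 °C → rt
Reagents that add atoms: 3-chloroperoxybenzoic acid, OOC(=O)c1cccc(Cl)c1
Why: The peracid adds to the C10 carbonyl to give the Criegee adduct, and the quaternary C5 shifts from C10 to the proximal peroxide oxygen antiperiplanar to the breaking O–O bond as 3-chlorobenzoate leaves, with retention at C5. The closest known reaction type is the Baeyer–Villiger oxidation of 2,2-disubstituted (α-quaternary) cyclohexanones, in which the tertiary alkyl group migrates. The oxepan-2-one ring arises by ring expansion through this 1,2-shift (oxygen inserted into the C5–C10 bond of the carbocycle), not by a cyclisation. No stereocentre is created: C5 keeps its configuration and C4 and C7 are spectators. The step needs regioselective migration of C5 over the C9 methylene, which the tertiary-over-primary migratory aptitude should secure even though the neighbouring sulfonate lowers the electron density at C5, and it needs chemoselectivity, which the electron-poor C2=C3 enoate and the masking of the allylic hydroxyl as its mesylate provide, while the buffer keeps the medium from ionising the allylic mesylate.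

Step 7
Reactants: 11 ethyl (2E,4R)-4-[(2R,4R)-2,4-dimethyl-7-oxooxepan-2-yl]-3-methyl-4-[(methylsulfonyl)oxy]but-2-enoate
Product: 13 ethyl (2E,4S,5R,7R)-4,5-epoxy-10-[methoxy(methyl)amino]-3,5,7-trimethyl-10-oxodec-2-enoate, via hydroxy amide mesylate 12 (not isolated)
Conditions: Me3Al, MeNH(OMe)·HCl, CH2Cl2, 0 °C → rt; aq. potassium sodium tartrate; K2CO3, EtOH, rt
Reagents that add atoms: N,O-dimethylhydroxylamine hydrochloride, CNOC.Cl
Why: Aminolysis of the s-trans seven-membered lactone by the aluminium amide (Weinreb amide formation, faster than attack on the conjugated ethyl ester) unmasks the C5 tertiary alcohol, whose alkoxide then displaces the C4 mesylate by intramolecular SN2 (3-exo-tet) with inversion at C4 and retention at C5 to give the (4S,5R) oxirane; ethanol as solvent makes any transesterification of the ethyl ester degenerate.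

Step 8
Reactants: 13 ethyl (2E,4S,5R,7R)-4,5-epoxy-10-[methoxy(methyl)amino]-3,5,7-trimethyl-10-oxodec-2-enoate
Product: 15 ethyl (2E,4S,5R,7R)-4,5-epoxy-10-hydroxy-3,5,7-trimethyldec-2-enoate, via aldehyde 14 (not isolated)
Conditions: Cp2Zr(H)Cl, THF, rt; then MeOH, NaBH4, 0 °C
Reagents that add atoms: none
Why: Reduction of the tertiary amide by the zirconium hydride stops at the aldehyde oxidation level and leaves esters alone, and borohydride then reduces only the aldehyde, not the β,β-disubstituted enoate or the oxirane.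

Step 9
Reactants: 15 ethyl (2E,4S,5R,7R)-4,5-epoxy-10-hydroxy-3,5,7-trimethyldec-2-enoate
Product: 16 ethyl (2E,4S,5R,7R)-4,5-epoxy-10-iodo-3,5,7-trimethyldec-2-enoate
Conditions: I2, PPh3, imidazole, CH2Cl2, 0 °C
Reagents that add atoms: iodine, II
Why: Appel-type iodination of the primary alcohol through the alkoxyphosphonium salt (SN2 by iodide), with imidazole taking up the acid so that the trisubstituted oxirane is not opened.

Step 10
Reactants: 16 ethyl (2E,4S,5R,7R)-4,5-epoxy-10-iodo-3,5,7-trimethyldec-2-enoate; 17 methyl acetoacetate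
Product: 19 1-ethyl 14-methyl (2E,4S,5R,7R)-4,5-epoxy-3,5,7-trimethyl-12-oxotetradec-2-enedioate, via acetoacetate dianion 18 (not isolated)
Conditions: 17, NaH then n-BuLi, THF, 0 °C; 16, 0 °C; AcOH
Reagents that add atoms: methyl acetoacetate 17, COC(=O)CC(C)=O
Why: γ-Alkylation of the acetoacetate dianion by the unhindered primary iodide (SN2) forms the C10–C11 bond and delivers C11–C14 as a β-keto ester, and at 0 °C this alkylation should outrun attack of the dianion on the hindered enoate or the trisubstituted oxirane.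

Step 11
Reactants: 19 1-ethyl 14-methyl (2E,4S,5R,7R)-4,5-epoxy-3,5,7-trimethyl-12-oxotetradec-2-enedioate; 20 (triisopropylsiloxy)methyl chloride
Product: 21 1-ethyl 14-methyl (2E,4S,5R,7R)-4,5-epoxy-3,5,7-trimethyl-12-oxo-13-{[(triisopropylsilyl)oxy]methyl}tetradec-2-enedioate (C13 epimers)
Conditions: NaH, THF, 0 °C; 20, 0 °C → rt
Reagents that add atoms: (triisopropylsiloxy)methyl chloride 20, CC(C)[Si](OCCl)(C(C)C)C(C)C
Why: C-Alkylation of the sodium enolate of the β-keto ester by an α-chloro ether in a weakly dissociating solvent (contact ion pair, carbon attack) installs the C13 branch as a silyl-protected hydroxymethyl group; one equivalent of base touches only the 1,3-dicarbonyl position, and C13 stays configurationally labile for step 12.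

Step 12
Reactants: 21 1-ethyl 14-methyl (2E,4S,5R,7R)-4,5-epoxy-3,5,7-trimethyl-12-oxo-13-{[(triisopropylsilyl)oxy]methyl}tetradec-2-enedioate
Product: 22 1-ethyl 14-methyl (2E,4S,5R,7R,12R,13R)-4,5-epoxy-12-hydroxy-3,5,7-trimethyl-13-{[(triisopropylsilyl)oxy]methyl}tetradec-2-enedioate
Conditions: ketoreductase (anti-selective), NADP+, i-PrOH, KH2PO4/K2HPO4 buffer pH 7, DMSO, 30 °C
Reagents that add atoms: none
Why: Dynamic reductive kinetic resolution by a ketoreductase: the C13 epimers of the α-substituted β-keto ester interconvert through the enol at neutral pH while the enzyme reduces only the (13R) epimer and delivers hydride to the carbonyl face that gives (12R), so both new stereocentres are set by the enzyme active site (anti pair).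

Step 13
Reactants: 22 1-ethyl 14-methyl (2E,4S,5R,7R,12R,13R)-4,5-epoxy-12-hydroxy-3,5,7-trimethyl-13-{[(triisopropylsilyl)oxy]methyl}tetradec-2-enedioate
Product: 23 1-ethyl 14-methyl (2E,4S,5R,7R,12R,13R)-4,5-epoxy-12-hydroxy-13-(hydroxymethyl)-3,5,7-trimethyltetradec-2-enedioate
Conditions: Bu4NF, AcOH, THF, 0 °C → rt
Reagents that add atoms: none
Why: Fluoride cleavage of the primary silyl ether, buffered by acetic acid so that no free alkoxide can start retro-aldol cleavage or C13 epimerisation; the oxirane and both esters are inert.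

Step 14
Reactants: 23 1-ethyl 14-methyl (2E,4S,5R,7R,12R,13R)-4,5-epoxy-12-hydroxy-13-(hydroxymethyl)-3,5,7-trimethyltetradec-2-enedioate
Product: 24 (2E,4S,5R,7R,12R,13R)-4,5-epoxy-12-hydroxy-13-(hydroxymethyl)-3,5,7-trimethyltetradec-2-enedioic acid
Conditions: LiOH, THF/H2O, 0 °C → rt; dilute HCl, 0 °C, to pH 4
Reagents that add atoms: lithium hydroxide, [Li+].[OH-]
Why: Saponification (acyl–oxygen cleavage by hydroxide) of the methyl and ethyl esters, in which the β-hydroxy carboxylate resists retro-aldol and C13 epimerisation and the electron-poor vinyl oxirane does not react with hydroxide, while brief cold acidification avoids acid opening of the oxirane.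

Compound list
1 | 4-methylcyclohexanone | CC1CCC(=O)CC1 | starting material
2 | trimethyl{[(4R)-4-methylcyclohex-1-en-1-yl]oxy}silane | C[Si](C)(C)OC1=CC[C@H](C)CC1 | intermediate
3 | iodomethane | CI | starting material
4 | lithium (4R)-4-methylcyclohex-1-en-1-olate | [Li]OC1=CC[C@H](C)CC1 | intermediate
5 | (4R)-2,4-dimethylcyclohexan-1-one (C2 epimers) | CC1C[C@H](C)CCC1=O | intermediate
6 | trimethyl{[(4R)-2,4-dimethylcyclohex-1-en-1-yl]oxy}silane | CC1=C(O[Si](C)(C)C)CC[C@@H](C)C1 | intermediate
7 | ethyl (2E)-3-methyl-4-oxobut-2-enoate | CCOC(=O)/C=C(\C)C=O | starting material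
8 | lithium (4R)-2,4-dimethylcyclohex-1-en-1-olate | [Li]OC1=C(C)C[C@H](C)CC1 | intermediate
9 | ethyl (2E,4R)-4-[(1R,5R)-1,5-dimethyl-2-oxocyclohexyl]-4-hydroxy-3-methylbut-2-enoate | O=C1CC[C@@H](C)C[C@]1(C)[C@H](O)/C(C)=C/C(=O)OCC | intermediate
10 | ethyl (2E,4R)-4-[(1R,5R)-1,5-dimethyl-2-oxocyclohexyl]-3-methyl-4-[(methylsulfonyl)oxy]but-2-enoate | O=C1CC[C@@H](C)C[C@]1(C)[C@H](OS(C)(=O)=O)/C(C)=C/C(=O)OCC | intermediate
11 | ethyl (2E,4R)-4-[(2R,4R)-2,4-dimethyl-7-oxooxepan-2-yl]-3-methyl-4-[(methylsulfonyl)oxy]but-2-enoate | O=C1CC[C@@H](C)C[C@@](C)(O1)[C@H](OS(C)(=O)=O)/C(C)=C/C(=O)OCC | intermediate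
12 | ethyl (2E,4R,5R,7R)-5-hydroxy-10-[methoxy(methyl)amino]-3,5,7-trimethyl-4-[(methylsulfonyl)oxy]-10-oxodec-2-enoate | CON(C)C(=O)CC[C@@H](C)C[C@@](C)(O)[C@H](OS(C)(=O)=O)/C(C)=C/C(=O)OCC | intermediate
13 | ethyl (2E,4S,5R,7R)-4,5-epoxy-10-[methoxy(methyl)amino]-3,5,7-trimethyl-10-oxodec-2-enoate | CON(C)C(=O)CC[C@@H](C)C[C@@]1(C)O[C@H]1/C(C)=C/C(=O)OCC | intermediate
14 | ethyl (2E,4S,5R,7R)-4,5-epoxy-3,5,7-trimethyl-10-oxodec-2-enoate | O=CCC[C@@H](C)C[C@@]1(C)O[C@H]1/C(C)=C/C(=O)OCC | intermediate
15 | ethyl (2E,4S,5R,7R)-4,5-epoxy-10-hydroxy-3,5,7-trimethyldec-2-enoate | OCCC[C@@H](C)C[C@@]1(C)O[C@H]1/C(C)=C/C(=O)OCC | intermediate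
16 | ethyl (2E,4S,5R,7R)-4,5-epoxy-10-iodo-3,5,7-trimethyldec-2-enoate | ICCC[C@@H](C)C[C@@]1(C)O[C@H]1/C(C)=C/C(=O)OCC | intermediate
17 | methyl acetoacetate (methyl 3-oxobutanoate) | COC(=O)CC(C)=O | starting material
18 | sodium lithium dianion of methyl acetoacetate | COC(=O)C=C([O-])[CH2-].[Na+].[Li+] | intermediate
19 | 1-ethyl 14-methyl (2E,4S,5R,7R)-4,5-epoxy-3,5,7-trimethyl-12-oxotetradec-2-enedioate | COC(=O)CC(=O)CCCC[C@@H](C)C[C@@]1(C)O[C@H]1/C(C)=C/C(=O)OCC | intermediate
20 | (triisopropylsiloxy)methyl chloride | CC(C)[Si](OCCl)(C(C)C)C(C)C | starting material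
21 | 1-ethyl 14-methyl (2E,4S,5R,7R)-4,5-epoxy-3,5,7-trimethyl-12-oxo-13-{[(triisopropylsilyl)oxy]methyl}tetradec-2-enedioate (C13 epimers) | COC(=O)C(CO[Si](C(C)C)(C(C)C)C(C)C)C(=O)CCCC[C@@H](C)C[C@@]1(C)O[C@H]1/C(C)=C/C(=O)OCC | intermediate
22 | 1-ethyl 14-methyl (2E,4S,5R,7R,12R,13R)-4,5-epoxy-12-hydroxy-3,5,7-trimethyl-13-{[(triisopropylsilyl)oxy]methyl}tetradec-2-enedioate | COC(=O)[C@H](CO[Si](C(C)C)(C(C)C)C(C)C)[C@H](O)CCCC[C@@H](C)C[C@@]1(C)O[C@H]1/C(C)=C/C(=O)OCC | intermediate
23 | 1-ethyl 14-methyl (2E,4S,5R,7R,12R,13R)-4,5-epoxy-12-hydroxy-13-(hydroxymethyl)-3,5,7-trimethyltetradec-2-enedioate | COC(=O)[C@H](CO)[C@H](O)CCCC[C@@H](C)C[C@@]1(C)O[C@H]1/C(C)=C/C(=O)OCC | intermediate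
24 | (2E,4S,5R,7R,12R,13R)-4,5-epoxy-12-hydroxy-13-(hydroxymethyl)-3,5,7-trimethyltetradec-2-enedioic acid | C/C(=C\C(=O)O)[C@@H]1O[C@]1(C)C[C@H](C)CCCC[C@@H](O)[C@@H](CO)C(=O)O | target

Total step count: 14. Longest linear sequence: 14 steps (1 to 24).

Steps most likely to fail

Step 6. The oxygen insertion may lose its direction: the inductive pull of the neighbouring sulfonate could depress the migratory aptitude of C5 enough for the C9 methylene to compete, or the hindered carbonyl could add the peracid too slowly. The fallback sets out from 9 and runs the oxidation on the free alcohol (mCPBA, NaHCO3, CH2Cl2), where C5 is more electron-rich and the hydroxyl can hydrogen-bond to the peracid. This should give ethyl (2E,4R)-4-[(2R,4R)-2,4-dimethyl-7-oxooxepan-2-yl]-4-hydroxy-3-methylbut-2-enoate F1, which is mesylated (MsCl, Et3N) and so comes back to the route at 11.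

Step 4. The carbon–carbon bond formation may be poorly controlled: the syn relationship between the C4 hydroxyl and the C5 methyl may erode in the closed transition state, or the adduct may equilibrate through retro-aldol. The fallback sets out from 9 obtained as a mixture of C4 epimers and corrects C4 by oxidation and reagent-controlled reduction after the ring expansion, where only one ketone remains. The unprotected mixture is oxidised (mCPBA, NaHCO3) to the hydroxy lactone F1 and its epimer ethyl (2E,4S)-4-[(2R,4R)-2,4-dimethyl-7-oxooxepan-2-yl]-4-hydroxy-3-methylbut-2-enoate F2. Dess–Martin periodinane converges both to ethyl (2E)-4-[(2R,4R)-2,4-dimethyl-7-oxooxepan-2-yl]-3-methyl-4-oxobut-2-enoate F3. Reduction with (S)-Me-CBS and catecholborane (1,2-selective, lactone untouched) should return the hydroxy lactone F1 as the (4R) alcohol if the tertiary C5 acts as the large substituent. Mesylation brings the material back to the route at 11.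

Step 12. Hydride transfer may occur on the wrong carbonyl face relative to C13, so that the syn pair forms, or the C13 epimers may be funnelled incompletely. The fallback sets out from 21 and accepts the more commonly found syn-selective dynamic reduction, giving 1-ethyl 14-methyl (2E,4S,5R,7R,12S,13R)-4,5-epoxy-12-hydroxy-3,5,7-trimethyl-13-{[(triisopropylsilyl)oxy]methyl}tetradec-2-enedioate F4, in which C13 is already correct. C12 is then inverted by Mitsunobu esterification (4-nitrobenzoic acid, PPh3, DIAD, THF) to 1-ethyl 14-methyl (2E,4S,5R,7R,12R,13R)-4,5-epoxy-3,5,7-trimethyl-12-[(4-nitrobenzoyl)oxy]-13-{[(triisopropylsilyl)oxy]methyl}tetradec-2-enedioate F5. Desilylation (Bu4NF, AcOH) gives 1-ethyl 14-methyl (2E,4S,5R,7R,12R,13R)-4,5-epoxy-13-(hydroxymethyl)-3,5,7-trimethyl-12-[(4-nitrobenzoyl)oxy]tetradec-2-enedioate F6. LiOH then cleaves the nitrobenzoate together with both esters, and the route is rejoined at 24.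

Further compounds
F1 | step 6 | ethyl (2E,4R)-4-[(2R,4R)-2,4-dimethyl-7-oxooxepan-2-yl]-4-hydroxy-3-methylbut-2-enoate | O=C1CC[C@@H](C)C[C@@](C)(O1)[C@H](O)/C(C)=C/C(=O)OCC
F2 | step 4 | ethyl (2E,4S)-4-[(2R,4R)-2,4-dimethyl-7-oxooxepan-2-yl]-4-hydroxy-3-methylbut-2-enoate | O=C1CC[C@@H](C)C[C@@](C)(O1)[C@@H](O)/C(C)=C/C(=O)OCC
F3 | step 4 | ethyl (2E)-4-[(2R,4R)-2,4-dimethyl-7-oxooxepan-2-yl]-3-methyl-4-oxobut-2-enoate | O=C1CC[C@@H](C)C[C@@](C)(O1)C(=O)/C(C)=C/C(=O)OCC
F4 | step 12 | 1-ethyl 14-methyl (2E,4S,5R,7R,12S,13R)-4,5-epoxy-12-hydroxy-3,5,7-trimethyl-13-{[(triisopropylsilyl)oxy]methyl}tetradec-2-enedioate | COC(=O)[C@H](CO[Si](C(C)C)(C(C)C)C(C)C)[C@@H](O)CCCC[C@@H](C)C[C@@]1(C)O[C@H]1/C(C)=C/C(=O)OCC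
F5 | step 12 | 1-ethyl 14-methyl (2E,4S,5R,7R,12R,13R)-4,5-epoxy-3,5,7-trimethyl-12-[(4-nitrobenzoyl)oxy]-13-{[(triisopropylsilyl)oxy]methyl}tetradec-2-enedioate | COC(=O)[C@H](CO[Si](C(C)C)(C(C)C)C(C)C)[C@H](OC(=O)c1ccc(cc1)[N+](=O)[O-])CCCC[C@@H](C)C[C@@]1(C)O[C@H]1/C(C)=C/C(=O)OCC
F6 | step 12 | 1-ethyl 14-methyl (2E,4S,5R,7R,12R,13R)-4,5-epoxy-13-(hydroxymethyl)-3,5,7-trimethyl-12-[(4-nitrobenzoyl)oxy]tetradec-2-enedioate | COC(=O)[C@H](CO)[C@H](OC(=O)c1ccc(cc1)[N+](=O)[O-])CCCC[C@@H](C)C[C@@]1(C)O[C@H]1/C(C)=C/C(=O)OCC
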